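**Retrosynthetic overview**

1. The target is a benzofuran (benzo ring A, furan ring B) whose C2 carries C5 of a 2,2-dimethylchroman (benzo ring C, pyran ring D). After removal of three silyl ethers, ring B is opened at O1–C2 and at the C2–aryl bond, giving a 2-ethynylphenol (ring A with the C7 side chain) and a chroman-5-yl triflate (rings C and D).
2. In rings C and D, the triflate oxygen at C5, the prenyl group at C6 (O-allyl, Claisen shift to C6, cross-metathesis) and the CH2 at C4 all derive from one 5-allyloxy-chroman-4-one.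
3. Ring D of that chromanone is cut at C3–C2 and at O1–C8a, leaving acetone (C2, both methyl groups and O1) and a 2-fluoroaryl methyl ketone. The enabling feature is that O1 sits on C8a, the ring C carbon ortho to C4a, and that C4 on C4a can be carried as a ketone. This one carbonyl makes C3 an enolate carbon and makes C8a–F a site for addition–elimination. The C5 oxygen peri to it later delivers the prenyl group, allows removal of the C4 oxygen and becomes the triflate.
4. Ring A comes from phloroglucinol. The (R)-stereocenter on the carbon attached to C7 is set by reagent control ((+)-sparteine-derived α-carbamoyloxy boronic ester), transferred by a stereospecific 1,2-aryl shift and kept through a Zweifel olefination. Ortho-formylation and alkyne homologation follow.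
5. Order of ring formation: ring C is bought (5-fluororesorcinol), ring D is closed in step 4, ring A is bought (phloroglucinol), ring B is closed in step 18.

Key step: step 4

Remark: chroman numbering (O1, C2, C3, C4, C4a, C5 to C8, C8a) is used for rings C and D and benzofuran numbering for rings A and B; pin = pinacolato.

**Route**

Step 1
Reactants: 1 5-fluorobenzene-1,3-diol
Product: 2 1-(2-fluoro-4,6-dihydroxyphenyl)ethan-1-one
Conditions: AcOH, ZnCl2, 130 °C
Reagents that add atoms: acetic acid, CC(=O)O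
Why: Nencki (Friedel–Crafts) acylation of the resorcinol; the carbon ortho to one hydroxyl, para to the other and next to fluorine (two equivalent positions) is the most activated and least crowded site.

Step 2
Reactants: 2 1-(2-fluoro-4,6-dihydroxyphenyl)ethan-1-one
Product: 3 1-{2-fluoro-6-hydroxy-4-[(triisopropylsilyl)oxy]phenyl}ethan-1-one
Conditions: iPr3SiCl (1.05 equiv), imidazole, DMF, 0 °C
Reagents that add atoms: triisopropylsilyl chloride, CC(C)[Si](Cl)(C(C)C)C(C)C
Why: Selective silylation; the hydroxyl para to the acetyl group is the more acidic and accessible one, whereas the ortho hydroxyl is held in a hydrogen bond to the carbonyl.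

Step 3
Reactants: 3 1-{2-fluoro-6-hydroxy-4-[(triisopropylsilyl)oxy]phenyl}ethan-1-one
Product: 4 1-{2-fluoro-6-(prop-2-en-1-yloxy)-4-[(triisopropylsilyl)oxy]phenyl}ethan-1-one
Conditions: allyl bromide, K2CO3, acetone, 56 °C
Reagents that add atoms: allyl bromide, C=CCBr
Why: Williamson etherification of the chelated phenol under anhydrous carbonate conditions; the allyl ether masks this oxygen for the key step and is the later source of the C6 side chain.

Step 4
Reactants: 4 1-{2-fluoro-6-(prop-2-en-1-yloxy)-4-[(triisopropylsilyl)oxy]phenyl}ethan-1-one; 5 acetone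
Product: 8 2,2-dimethyl-5-(prop-2-en-1-yloxy)-7-[(triisopropylsilyl)oxy]-2,3-dihydro-4H-chromen-4-one, via lithium enolate 6 (not isolated), via lithium aldolate 7 (not isolated)
Conditions: LiN(iPr)2 (1.05 equiv), THF, −78 °C; acetone (3 equiv), −78 °C; then DMPU, −78 → 45 °C
Reagents that add atoms: none
Why: Kinetic deprotonation of the acetyl CH3 (the only enolizable site, the future C3) gives 6, which adds to acetone at −78 °C to form the C3–C2 bond in tertiary alkoxide 7; on warming with DMPU this alkoxide attacks C8a, the fluorine-bearing carbon ortho to the ketone, and loss of fluoride forms the O1–C8a bond. The closest known reaction types are the lithium-enolate aldol addition to ketones and the ketone-activated intramolecular SNAr ring closure used for chromones and 4-quinolones, here run as a domino aldol–SNAr annulation. Ring D closes by addition–elimination of the oxygen nucleophile at an sp2 carbon, 6-endo-trig with respect to the C4a=C8a bond conjugated to the C4 carbonyl (6-exo-trig with respect to C8a=C8), the carbonyl taking up the charge of the adduct. No stereocenter is formed. The step needs cross-aldol over self-condensation of acetone, secured by the preformed enolate at low temperature, and ring closure that outruns loss of material, secured because retro-aldol only returns 6 and acetone whereas fluoride loss is irreversible; the site of C–O bond formation is fixed because C8a holds the only leaving group and is the only ring carbon the three-atom tether can reach. The allyl ether and the silyl ether are inert to the amide base and to the alkoxide.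

Step 5
Reactants: 8 2,2-dimethyl-5-(prop-2-en-1-yloxy)-7-[(triisopropylsilyl)oxy]-2,3-dihydro-4H-chromen-4-one
Product: 9 5-hydroxy-2,2-dimethyl-6-(prop-2-en-1-yl)-7-[(triisopropylsilyl)oxy]-2,3-dihydro-4H-chromen-4-one
Conditions: PhNEt2, 190 °C
Reagents that add atoms: none
Why: Aromatic Claisen rearrangement; the allyl group moves from O5 to C6, the only free ortho carbon (C4a is fully substituted), and rearomatization is favoured by the hydrogen bond of the new phenol to the C4 carbonyl.

Step 6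
Reactants: 9 5-hydroxy-2,2-dimethyl-6-(prop-2-en-1-yl)-7-[(triisopropylsilyl)oxy]-2,3-dihydro-4H-chromen-4-one
Product: 10 5-hydroxy-2,2-dimethyl-6-(3-methylbut-2-en-1-yl)-7-[(triisopropylsilyl)oxy]-2,3-dihydro-4H-chromen-4-one
Conditions: 2-methylbut-2-ene (excess), second-generation Grubbs catalyst (5 mol %), CH2Cl2, 40 °C
Reagents that add atoms: 2-methylbut-2-ene, CC=C(C)C
Why: Olefin cross-metathesis of the terminal allyl group with excess 2-methylbut-2-ene, the standard allyl-to-prenyl conversion; the chelated phenol and the silyl ether are tolerated.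

Step 7
Reactants: 10 5-hydroxy-2,2-dimethyl-6-(3-methylbut-2-en-1-yl)-7-[(triisopropylsilyl)oxy]-2,3-dihydro-4H-chromen-4-one
Product: 13 2,2-dimethyl-6-(3-methylbut-2-en-1-yl)-7-[(triisopropylsilyl)oxy]-3,4-dihydro-2H-chromen-5-ol, via ethyl carbonate 11 (not isolated), via ortho-quinone methide 12 (not isolated)
Conditions: ClCO2Et, Et3N, THF, 0 °C; then NaBH4, H2O, 0 → 25 °C
Reagents that add atoms: none
Why: Reductive deoxygenation of an ortho-hydroxyaryl ketone through its ethyl carbonate: hydride reduces C4=O, the alkoxide takes over the ethoxycarbonyl group and is expelled to give 12, which accepts a second hydride at C4; no acid and no hydrogenation are involved, so the prenyl group and the silyl ether should survive.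

Step 8
Reactants: 13 2,2-dimethyl-6-(3-methylbut-2-en-1-yl)-7-[(triisopropylsilyl)oxy]-3,4-dihydro-2H-chromen-5-ol
Product: 14 2,2-dimethyl-6-(3-methylbut-2-en-1-yl)-7-[(triisopropylsilyl)oxy]-3,4-dihydro-2H-chromen-5-yl trifluoromethanesulfonate
Conditions: PhNTf2, Et3N, DMAP (cat.), CH2Cl2, 25 °C
Reagents that add atoms: N-phenylbis(trifluoromethanesulfonimide), O=S(=O)(N(c1ccccc1)S(=O)(=O)C(F)(F)F)C(F)(F)F
Why: O-Sulfonylation of the hindered phenol with a mild triflyl donor gives the aryl triflate for cross-coupling without exposing the prenyl group to strong acid.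

Step 9
Reactants: 15 ethanol; 16 N,N-diisopropylcarbamoyl chloride
Product: 17 ethyl N,N-diisopropylcarbamate
Conditions: Et3N, CH2Cl2, 40 °C
Reagents that add atoms: none
Why: Nucleophilic acyl substitution gives the O-alkyl carbamate needed for asymmetric deprotonation.

Step 10
Reactants: 17 ethyl N,N-diisopropylcarbamate
Product: 19 (1R)-1-(4,4,5,5-tetramethyl-1,3,2-dioxaborolan-2-yl)ethyl N,N-diisopropylcarbamate, via lithiated carbamate 18 (not isolated)
Conditions: s-BuLi, (+)-sparteine, Et2O, −78 °C; then iPrOB(pin), −78 → 25 °C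
Reagents that add atoms: 2-isopropoxy-4,4,5,5-tetramethyl-1,3,2-dioxaborolane, CC(C)OB1OC(C)(C)C(C)(C)O1
Why: Sparteine-mediated enantioselective deprotonation of an O-alkyl carbamate (Hoppe) followed by borylation with retention; the chiral diamine sets the stereocenter, (+)-sparteine being expected to give the (R)-configured lithium compound and hence the (R)-boronic ester.

Step 11
Reactants: 20 benzene-1,3,5-triol (phloroglucinol)
Product: 21 3,5-bis[(triisopropylsilyl)oxy]phenol
Conditions: iPr3SiCl (2.0 equiv), imidazole, DMF, 0 → 25 °C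
Reagents that add atoms: triisopropylsilyl chloride, CC(C)[Si](Cl)(C(C)C)C(C)C
Why: Statistical double silylation of a triol with three equivalent hydroxyls; only the degree of silylation has to be controlled, and mono- and tris-ethers can be recycled.

Step 12
Reactants: 21 3,5-bis[(triisopropylsilyl)oxy]phenol
Product: 22 3,5-bis[(triisopropylsilyl)oxy]phenyl N,N-diethylcarbamate
Conditions: NaH, THF, 0 °C; Et2NCOCl, 25 °C
Reagents that add atoms: N,N-diethylcarbamoyl chloride, CCN(CC)C(Cl)=O
Why: O-Carbamoylation of the phenoxide installs the directing group for ortho-metalation and marks the oxygen that will become O1 of ring B.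

Step 13
Reactants: 22 3,5-bis[(triisopropylsilyl)oxy]phenyl N,N-diethylcarbamate; 19 (1R)-1-(4,4,5,5-tetramethyl-1,3,2-dioxaborolan-2-yl)ethyl N,N-diisopropylcarbamate
Product: 25 2-[(1S)-1-(4,4,5,5-tetramethyl-1,3,2-dioxaborolan-2-yl)ethyl]-3,5-bis[(triisopropylsilyl)oxy]phenyl N,N-diethylcarbamate, via aryllithium 23 (not isolated), via boronate complex 24 (not isolated)
Conditions: s-BuLi, TMEDA, THF, −78 °C; 19, −78 °C; then MgBr2·OEt2, −78 → 40 °C
Reagents that add atoms: none
Why: Directed ortho-metalation next to the carbamate (the two ortho positions are equivalent, the carbon between the silyl ethers is shielded), addition of 23 to boron and stereospecific 1,2-aryl shift of 24 with expulsion of the carbamate and inversion at carbon (Matteson-type homologation), which should turn the (R)-reagent into the (S)-benzylic boronic ester.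

Step 14
Reactants: 25 2-[(1S)-1-(4,4,5,5-tetramethyl-1,3,2-dioxaborolan-2-yl)ethyl]-3,5-bis[(triisopropylsilyl)oxy]phenyl N,N-diethylcarbamate
Product: 28 2-[(2R)-3-methylbut-3-en-2-yl]-3,5-bis[(triisopropylsilyl)oxy]phenyl N,N-diethylcarbamate, via alkenylboronate complex 26 (not isolated), via iodo boronic ester 27 (not isolated)
Conditions: 2-bromopropene, t-BuLi (2 equiv), THF, −78 °C; 25, −78 → 0 °C; I2, MeOH, −78 °C; NaOMe, −78 → 25 °C
Reagents that add atoms: 2-bromopropene, CC(Br)=C
Why: Zweifel olefination: isopropenyllithium adds to boron, iodine triggers 1,2-migration of the benzylic carbon with retention, and methoxide-induced elimination from 27 gives the 1,1-disubstituted alkene; the spatial arrangement is kept and the descriptor changes from S to R only through the priority rules.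

Step 15
Reactants: 28 2-[(2R)-3-methylbut-3-en-2-yl]-3,5-bis[(triisopropylsilyl)oxy]phenyl N,N-diethylcarbamate
Product: 29 2-[(2R)-3-methylbut-3-en-2-yl]-3,5-bis[(triisopropylsilyl)oxy]phenol
Conditions: LiAlH4, THF, 0 → 25 °C
Reagents that add atoms: none
Why: Hydride cleavage of the aryl carbamate frees the phenol without acid, so the alkene next to the new hydroxyl should not cyclize and the stereocenter is not touched.

Step 16
Reactants: 29 2-[(2R)-3-methylbut-3-en-2-yl]-3,5-bis[(triisopropylsilyl)oxy]phenol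
Product: 30 2-hydroxy-3-[(2R)-3-methylbut-3-en-2-yl]-4,6-bis[(triisopropylsilyl)oxy]benzaldehyde
Conditions: MgCl2, Et3N, (CH2O)n, THF, 66 °C
Reagents that add atoms: formaldehyde (from paraformaldehyde), C=O
Why: Casnati–Skattebøl ortho-formylation; the magnesium phenoxide delivers formaldehyde to the only free ortho carbon, a second equivalent of formaldehyde acts as hydride acceptor, and the conditions are not acidic.

Step 17
Reactants: 30 2-hydroxy-3-[(2R)-3-methylbut-3-en-2-yl]-4,6-bis[(triisopropylsilyl)oxy]benzaldehyde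
Product: 31 2-ethynyl-6-[(2R)-3-methylbut-3-en-2-yl]-3,5-bis[(triisopropylsilyl)oxy]phenol
Conditions: (MeO)2P(O)CHN2, KOtBu (2.2 equiv), THF, −78 → 0 °C
Reagents that add atoms: dimethyl (diazomethyl)phosphonate, COP(=O)(OC)C=[N+]=[N-]
Why: Seyferth–Gilbert homologation of the aldehyde to the terminal alkyne at low temperature, chosen over carbonate in methanol to spare the aryl silyl ethers.

Step 18
Reactants: 31 2-ethynyl-6-[(2R)-3-methylbut-3-en-2-yl]-3,5-bis[(triisopropylsilyl)oxy]phenol; 14 2,2-dimethyl-6-(3-methylbut-2-en-1-yl)-7-[(triisopropylsilyl)oxy]-3,4-dihydro-2H-chromen-5-yl trifluoromethanesulfonate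
Product: 33 2-{2,2-dimethyl-6-(3-methylbut-2-en-1-yl)-7-[(triisopropylsilyl)oxy]-3,4-dihydro-2H-chromen-5-yl}-7-[(2R)-3-methylbut-3-en-2-yl]-4,6-bis[(triisopropylsilyl)oxy]-1-benzofuran, via diaryl alkyne 32 (not isolated)
Conditions: Pd(PPh3)4 (5 mol %), CuI (10 mol %), Et3N, DMF, 70 °C
Reagents that add atoms: none
Why: Sonogashira coupling of the aryl triflate with the 2-ethynylphenol, followed in the same flask by 5-endo-dig attack of the phenol oxygen on the metal-activated alkyne (known benzofuran synthesis from 2-ethynylphenols and aryl triflates); only the free hydroxyl between the alkyne and the side chain can cyclize, because the other oxygen ortho to the alkyne is silylated.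

Step 19
Reactants: 33 2-{2,2-dimethyl-6-(3-methylbut-2-en-1-yl)-7-[(triisopropylsilyl)oxy]-3,4-dihydro-2H-chromen-5-yl}-7-[(2R)-3-methylbut-3-en-2-yl]-4,6-bis[(triisopropylsilyl)oxy]-1-benzofuran
Product: 34 2-[7-hydroxy-2,2-dimethyl-6-(3-methylbut-2-en-1-yl)-3,4-dihydro-2H-chromen-5-yl]-7-[(2R)-3-methylbut-3-en-2-yl]-1-benzofuran-4,6-diol
Conditions: Bu4NF, AcOH, THF, 0 → 25 °C
Reagents that add atoms: none
Why: Buffered fluoride cleavage of the three aryl silyl ethers; no acid is used, so neither the prenyl group nor the 3-methylbut-3-en-2-yl group should cyclize onto a neighbouring phenol.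

**Compound list**

1 | 5-fluorobenzene-1,3-diol | Oc1cc(O)cc(F)c1 | starting material
2 | 1-(2-fluoro-4,6-dihydroxyphenyl)ethan-1-one | CC(=O)c1c(O)cc(O)cc1F | intermediate
3 | 1-{2-fluoro-6-hydroxy-4-[(triisopropylsilyl)oxy]phenyl}ethan-1-one | CC(=O)c1c(O)cc(O[Si](C(C)C)(C(C)C)C(C)C)cc1F | intermediate
4 | 1-{2-fluoro-6-(prop-2-en-1-yloxy)-4-[(triisopropylsilyl)oxy]phenyl}ethan-1-one | CC(=O)c1c(OCC=C)cc(O[Si](C(C)C)(C(C)C)C(C)C)cc1F | intermediate
5 | acetone | CC(C)=O | starting material
6 | lithium 1-{2-fluoro-6-(prop-2-en-1-yloxy)-4-[(triisopropylsilyl)oxy]phenyl}ethen-1-olate (not isolated) | [Li+].C=C([O-])c1c(OCC=C)cc(O[Si](C(C)C)(C(C)C)C(C)C)cc1F | intermediate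
7 | lithium 4-{2-fluoro-6-(prop-2-en-1-yloxy)-4-[(triisopropylsilyl)oxy]phenyl}-2-methyl-4-oxobutan-2-olate (not isolated) | [Li+].CC(C)([O-])CC(=O)c1c(OCC=C)cc(O[Si](C(C)C)(C(C)C)C(C)C)cc1F | intermediate
8 | 2,2-dimethyl-5-(prop-2-en-1-yloxy)-7-[(triisopropylsilyl)oxy]-2,3-dihydro-4H-chromen-4-one | CC1(C)CC(=O)c2c(OCC=C)cc(O[Si](C(C)C)(C(C)C)C(C)C)cc2O1 | intermediate
9 | 5-hydroxy-2,2-dimethyl-6-(prop-2-en-1-yl)-7-[(triisopropylsilyl)oxy]-2,3-dihydro-4H-chromen-4-one | CC1(C)CC(=O)c2c(O)c(CC=C)c(O[Si](C(C)C)(C(C)C)C(C)C)cc2O1 | intermediate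
10 | 5-hydroxy-2,2-dimethyl-6-(3-methylbut-2-en-1-yl)-7-[(triisopropylsilyl)oxy]-2,3-dihydro-4H-chromen-4-one | CC1(C)CC(=O)c2c(O)c(CC=C(C)C)c(O[Si](C(C)C)(C(C)C)C(C)C)cc2O1 | intermediate
11 | ethyl 2,2-dimethyl-6-(3-methylbut-2-en-1-yl)-4-oxo-7-[(triisopropylsilyl)oxy]-3,4-dihydro-2H-chromen-5-yl carbonate (not isolated) | CCOC(=O)Oc1c(CC=C(C)C)c(O[Si](C(C)C)(C(C)C)C(C)C)cc2OC(C)(C)CC(=O)c12 | intermediate
12 | 2,2-dimethyl-6-(3-methylbut-2-en-1-yl)-7-[(triisopropylsilyl)oxy]-2,3-dihydro-5H-chromen-5-one, the ortho-quinone methide (not isolated) | CC1(C)CC=C2C(=O)C(CC=C(C)C)=C(O[Si](C(C)C)(C(C)C)C(C)C)C=C2O1 | intermediate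
13 | 2,2-dimethyl-6-(3-methylbut-2-en-1-yl)-7-[(triisopropylsilyl)oxy]-3,4-dihydro-2H-chromen-5-ol | CC1(C)CCc2c(O)c(CC=C(C)C)c(O[Si](C(C)C)(C(C)C)C(C)C)cc2O1 | intermediate
14 | 2,2-dimethyl-6-(3-methylbut-2-en-1-yl)-7-[(triisopropylsilyl)oxy]-3,4-dihydro-2H-chromen-5-yl trifluoromethanesulfonate | CC1(C)CCc2c(OS(=O)(=O)C(F)(F)F)c(CC=C(C)C)c(O[Si](C(C)C)(C(C)C)C(C)C)cc2O1 | intermediate
15 | ethanol | CCO | starting material
16 | N,N-diisopropylcarbamoyl chloride | CC(C)N(C(C)C)C(Cl)=O | starting material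
17 | ethyl N,N-diisopropylcarbamate | CCOC(=O)N(C(C)C)C(C)C | intermediate
18 | (1R)-1-lithioethyl N,N-diisopropylcarbamate, (+)-sparteine complex (not isolated) | C[C@@H]([Li])OC(=O)N(C(C)C)C(C)C | intermediate
19 | (1R)-1-(4,4,5,5-tetramethyl-1,3,2-dioxaborolan-2-yl)ethyl N,N-diisopropylcarbamate | C[C@H](OC(=O)N(C(C)C)C(C)C)B1OC(C)(C)C(C)(C)O1 | intermediate
20 | benzene-1,3,5-triol (phloroglucinol) | Oc1cc(O)cc(O)c1 | starting material
21 | 3,5-bis[(triisopropylsilyl)oxy]phenol | Oc1cc(O[Si](C(C)C)(C(C)C)C(C)C)cc(O[Si](C(C)C)(C(C)C)C(C)C)c1 | intermediate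
22 | 3,5-bis[(triisopropylsilyl)oxy]phenyl N,N-diethylcarbamate | CCN(CC)C(=O)Oc1cc(O[Si](C(C)C)(C(C)C)C(C)C)cc(O[Si](C(C)C)(C(C)C)C(C)C)c1 | intermediate
23 | 2-lithio-3,5-bis[(triisopropylsilyl)oxy]phenyl N,N-diethylcarbamate (not isolated) | [Li]c1c(OC(=O)N(CC)CC)cc(O[Si](C(C)C)(C(C)C)C(C)C)cc1O[Si](C(C)C)(C(C)C)C(C)C | intermediate
24 | lithium boronate complex of 23 and 19, aryl and (1R)-1-(carbamoyloxy)ethyl on boron (not isolated) | [Li+].C[C@H](OC(=O)N(C(C)C)C(C)C)[B-]1(OC(C)(C)C(C)(C)O1)c1c(OC(=O)N(CC)CC)cc(O[Si](C(C)C)(C(C)C)C(C)C)cc1O[Si](C(C)C)(C(C)C)C(C)C | intermediate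
25 | 2-[(1S)-1-(4,4,5,5-tetramethyl-1,3,2-dioxaborolan-2-yl)ethyl]-3,5-bis[(triisopropylsilyl)oxy]phenyl N,N-diethylcarbamate | C[C@H](B1OC(C)(C)C(C)(C)O1)c1c(OC(=O)N(CC)CC)cc(O[Si](C(C)C)(C(C)C)C(C)C)cc1O[Si](C(C)C)(C(C)C)C(C)C | intermediate
26 | lithium isopropenyl boronate complex of 25 (not isolated) | [Li+].C[C@H]([B-]1(OC(C)(C)C(C)(C)O1)C(C)=C)c1c(OC(=O)N(CC)CC)cc(O[Si](C(C)C)(C(C)C)C(C)C)cc1O[Si](C(C)C)(C(C)C)C(C)C | intermediate
27 | 2-[4-iodo-3-methyl-3-(4,4,5,5-tetramethyl-1,3,2-dioxaborolan-2-yl)butan-2-yl]-3,5-bis[(triisopropylsilyl)oxy]phenyl N,N-diethylcarbamate, benzylic configuration retained, epimers at the boron-bearing carbon (not isolated) | C[C@H](C(C)(CI)B1OC(C)(C)C(C)(C)O1)c1c(OC(=O)N(CC)CC)cc(O[Si](C(C)C)(C(C)C)C(C)C)cc1O[Si](C(C)C)(C(C)C)C(C)C | intermediate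
28 | 2-[(2R)-3-methylbut-3-en-2-yl]-3,5-bis[(triisopropylsilyl)oxy]phenyl N,N-diethylcarbamate | C=C(C)[C@@H](C)c1c(OC(=O)N(CC)CC)cc(O[Si](C(C)C)(C(C)C)C(C)C)cc1O[Si](C(C)C)(C(C)C)C(C)C | intermediate
29 | 2-[(2R)-3-methylbut-3-en-2-yl]-3,5-bis[(triisopropylsilyl)oxy]phenol | C=C(C)[C@@H](C)c1c(O)cc(O[Si](C(C)C)(C(C)C)C(C)C)cc1O[Si](C(C)C)(C(C)C)C(C)C | intermediate
30 | 2-hydroxy-3-[(2R)-3-methylbut-3-en-2-yl]-4,6-bis[(triisopropylsilyl)oxy]benzaldehyde | C=C(C)[C@@H](C)c1c(O)c(C=O)c(O[Si](C(C)C)(C(C)C)C(C)C)cc1O[Si](C(C)C)(C(C)C)C(C)C | intermediate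
31 | 2-ethynyl-6-[(2R)-3-methylbut-3-en-2-yl]-3,5-bis[(triisopropylsilyl)oxy]phenol | C=C(C)[C@@H](C)c1c(O)c(C#C)c(O[Si](C(C)C)(C(C)C)C(C)C)cc1O[Si](C(C)C)(C(C)C)C(C)C | intermediate
32 | 2-({2,2-dimethyl-6-(3-methylbut-2-en-1-yl)-7-[(triisopropylsilyl)oxy]-3,4-dihydro-2H-chromen-5-yl}ethynyl)-6-[(2R)-3-methylbut-3-en-2-yl]-3,5-bis[(triisopropylsilyl)oxy]phenol (not isolated) | C=C(C)[C@@H](C)c1c(O)c(C#Cc2c(CC=C(C)C)c(O[Si](C(C)C)(C(C)C)C(C)C)cc3OC(C)(C)CCc23)c(O[Si](C(C)C)(C(C)C)C(C)C)cc1O[Si](C(C)C)(C(C)C)C(C)C | intermediate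
33 | 2-{2,2-dimethyl-6-(3-methylbut-2-en-1-yl)-7-[(triisopropylsilyl)oxy]-3,4-dihydro-2H-chromen-5-yl}-7-[(2R)-3-methylbut-3-en-2-yl]-4,6-bis[(triisopropylsilyl)oxy]-1-benzofuran | C=C(C)[C@@H](C)c1c(O[Si](C(C)C)(C(C)C)C(C)C)cc(O[Si](C(C)C)(C(C)C)C(C)C)c2cc(-c3c(CC=C(C)C)c(O[Si](C(C)C)(C(C)C)C(C)C)cc4c3CCC(C)(C)O4)oc12 | intermediate
34 | 2-[7-hydroxy-2,2-dimethyl-6-(3-methylbut-2-en-1-yl)-3,4-dihydro-2H-chromen-5-yl]-7-[(2R)-3-methylbut-3-en-2-yl]-1-benzofuran-4,6-diol | C=C(C)[C@@H](C)c1c(O)cc(O)c2cc(-c3c(CC=C(C)C)c(O)cc4c3CCC(C)(C)O4)oc12 | target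

**Summary**

Total step count: 19.
Longest linear sequence: 10 steps (steps 1 to 8, then 18 and 19).

Steps most likely to fail:

Step 4. The risk is retro-aldol fragmentation of the lithium aldolate and self-condensation of acetone running faster than fluoride displacement on the electron-rich ring. The fallback sets out from 4 and comes back at 8. The enolate of 4 is added to acetone as before, but aldolate 7 is trapped cold with MsCl and Et3N and eliminated with DBU to give the enone 1-{2-fluoro-6-(prop-2-en-1-yloxy)-4-[(triisopropylsilyl)oxy]phenyl}-3-methylbut-2-en-1-one F1. NaH and 2-(methylsulfonyl)ethanol in DMF at 25 °C then replace fluoride by oxygen, first giving the aryl ether 1-{2-[2-(methylsulfonyl)ethoxy]-6-(prop-2-en-1-yloxy)-4-[(triisopropylsilyl)oxy]phenyl}-3-methylbut-2-en-1-one F2. In the same flask F2 loses methyl vinyl sulfone to give the phenoxide of 1-{2-hydroxy-6-(prop-2-en-1-yloxy)-4-[(triisopropylsilyl)oxy]phenyl}-3-methylbut-2-en-1-one F3, which closes to 8 by the classical 6-endo oxa-Michael addition of 2-hydroxyaryl prenyl ketones.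

Step 13. The risk is incomplete ortho-lithiation beside the bulky silyl ether, anionic Fries migration of the carbamate on warming, or a slow 1,2-aryl shift of the crowded boronate complex with erosion of configuration. The fallback sets out from 21 and comes back at 29, bypassing steps 12 to 15. Mitsunobu etherification of 21 with (E)-2-methylbut-2-en-1-ol (PPh3, diisopropyl azodicarboxylate, THF) gives 1-{[(2E)-2-methylbut-2-en-1-yl]oxy}-3,5-bis[(triisopropylsilyl)oxy]benzene F4. Thermal aromatic Claisen rearrangement (PhNEt2, 180 °C) to either of the two equivalent ortho carbons gives racemic 2-(3-methylbut-3-en-2-yl)-3,5-bis[(triisopropylsilyl)oxy]phenol F5. The enantiomers are separated by preparative chromatography on a chiral stationary phase, and the (R)-enantiomer is 29.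

Step 18. The risk is slow oxidative addition of zerovalent palladium into the doubly ortho-substituted, electron-rich triflate, which would leave time for oxidative homocoupling or premature cycloisomerization of the ethynylphenol. The fallback sets out from 31 and comes back at 33. Compound 31 is cycloisomerized on purpose (CuI, Et3N, DMF, 80 °C) to 7-[(2R)-3-methylbut-3-en-2-yl]-4,6-bis[(triisopropylsilyl)oxy]-1-benzofuran F6. Deprotonation at C2 with n-BuLi at −78 °C and trapping with iPrOB(pin) gives 2-(4,4,5,5-tetramethyl-1,3,2-dioxaborolan-2-yl)-7-[(2R)-3-methylbut-3-en-2-yl]-4,6-bis[(triisopropylsilyl)oxy]-1-benzofuran F7. Suzuki–Miyaura coupling of F7 with triflate 14 (Pd(OAc)2, SPhos, K3PO4, toluene/H2O, 80 °C) gives 33.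

Further compounds
F1 | step 4 | 1-{2-fluoro-6-(prop-2-en-1-yloxy)-4-[(triisopropylsilyl)oxy]phenyl}-3-methylbut-2-en-1-one | CC(C)=CC(=O)c1c(OCC=C)cc(O[Si](C(C)C)(C(C)C)C(C)C)cc1F
F2 | step 4 | 1-{2-[2-(methylsulfonyl)ethoxy]-6-(prop-2-en-1-yloxy)-4-[(triisopropylsilyl)oxy]phenyl}-3-methylbut-2-en-1-one | CC(C)=CC(=O)c1c(OCC=C)cc(O[Si](C(C)C)(C(C)C)C(C)C)cc1OCCS(C)(=O)=O
F3 | step 4 | 1-{2-hydroxy-6-(prop-2-en-1-yloxy)-4-[(triisopropylsilyl)oxy]phenyl}-3-methylbut-2-en-1-one | CC(C)=CC(=O)c1c(OCC=C)cc(O[Si](C(C)C)(C(C)C)C(C)C)cc1O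
F4 | step 13 | 1-{[(2E)-2-methylbut-2-en-1-yl]oxy}-3,5-bis[(triisopropylsilyl)oxy]benzene | C/C=C(\C)COc1cc(O[Si](C(C)C)(C(C)C)C(C)C)cc(O[Si](C(C)C)(C(C)C)C(C)C)c1
F5 | step 13 | racemic 2-(3-methylbut-3-en-2-yl)-3,5-bis[(triisopropylsilyl)oxy]phenol | C=C(C)C(C)c1c(O)cc(O[Si](C(C)C)(C(C)C)C(C)C)cc1O[Si](C(C)C)(C(C)C)C(C)C
F6 | step 18 | 7-[(2R)-3-methylbut-3-en-2-yl]-4,6-bis[(triisopropylsilyl)oxy]-1-benzofuran | C=C(C)[C@@H](C)c1c(O[Si](C(C)C)(C(C)C)C(C)C)cc(O[Si](C(C)C)(C(C)C)C(C)C)c2ccoc12
F7 | step 18 | 2-(4,4,5,5-tetramethyl-1,3,2-dioxaborolan-2-yl)-7-[(2R)-3-methylbut-3-en-2-yl]-4,6-bis[(triisopropylsilyl)oxy]-1-benzofuran | C=C(C)[C@@H](C)c1c(O[Si](C(C)C)(C(C)C)C(C)C)cc(O[Si](C(C)C)(C(C)C)C(C)C)c2cc(B3OC(C)(C)C(C)(C)O3)oc12
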